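**Retrosynthetic overview**

1. The side chain is numbered C1' (ArCH2) to C16'. The strategy rests on the 2,8-dioxabicyclo[3.2.1]octane, whose oxolane (C4'–C5'–C6'–C7'–O) and 1,3-dioxane (C4'–O–C7'–C8'–C9'–O) share the ketal carbon C4' and the methyl-bearing quaternary bridgehead C7'; the C7'–O carbon lies 1,3 to the allylic C9'–O carbon and 1,4 to C4'.
2. Both ring C–O bonds (C7'–O and C9'O–C4') are cut at once, back to an acyclic 4'-keto-9'-hydroxy chain with a C7'=CH2 group; the methylene carbon becomes the C7' methyl.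
3. The chain is cut at C5'–C6' into a western methyl ketone (C1'–C5', carrying C2' and C3') and an eastern allylic iodide (C6'–C16', carrying C9').
4. West: aryl–C1' by opening methyl (R)-glycidate with the aryl Grignard reagent, then C3' by chelation-controlled addition of an acetyl anion equivalent to an α-benzyloxy ketone. East: C8'–C9' by catalytic asymmetric allylation of geranial with a 2-(chloromethyl)allyl stannane.
5. Ring order: no ring is closed until the chain is complete; the oxolane and then the 1,3-dioxane form in one operation, followed by desilylation, diacetylation and conversion of the dimethoxyarene into the hydroquinone through the quinone.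

Key step: step 14

Remark (abbreviations): Ar = 2,5-dimethoxy-4-methylphenyl; Bn = benzyl; TBS = tert-butyldimethylsilyl; TES = triethylsilyl.
Remark (assumption): geranial is used as the isomerically pure E aldehyde; if only the E/Z mixture is at hand it is made from geraniol with MnO2.

Step 1
Reactants: 1 1-bromo-2,5-dimethoxy-4-methylbenzene; 2 methyl (R)-oxirane-2-carboxylate (methyl (R)-glycidate)
Product: 4 methyl (R)-3-(2,5-dimethoxy-4-methylphenyl)-2-hydroxypropanoate, via aryl Grignard reagent 3 (not isolated)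
Conditions: Mg, THF, rt → 50 °C; CuI (10 mol %), then 2, −40 → −20 °C; aq NH4Cl
Reagents that add atoms: none
Why: Copper-catalysed Grignard opening of a terminal epoxide: the aryl copper species from 3 and CuI attacks the unsubstituted CH2 of the glycidate faster than 3 adds to the ester at −40 °C, and C2 is not touched, so the (R) centre of 2 becomes C2' unchanged.

Step 2
Reactants: 4 methyl (R)-3-(2,5-dimethoxy-4-methylphenyl)-2-hydroxypropanoate
Product: 5 methyl (R)-2-(benzyloxy)-3-(2,5-dimethoxy-4-methylphenyl)propanoate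
Conditions: BnBr, Ag2O, Et2O, rt, dark
Reagents that add atoms: benzyl bromide BrCc1ccccc1
Why: Williamson-type O-benzylation under neutral Ag2O activation of the bromide, which avoids the enolate of the α-hydroxy ester and so should keep C2' intact.

Step 3
Reactants: 5 methyl (R)-2-(benzyloxy)-3-(2,5-dimethoxy-4-methylphenyl)propanoate
Product: 6 (R)-2-(benzyloxy)-3-(2,5-dimethoxy-4-methylphenyl)-N-methoxy-N-methylpropanamide
Conditions: MeNHOMe·HCl, i-PrMgCl, THF, −20 → 0 °C; 1 M HCl
Reagents that add atoms: N,O-dimethylhydroxylamine hydrochloride CNOC.Cl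
Why: Weinreb amide formation by aminolysis of the ester with the chloromagnesium amide, which is fast below 0 °C and too weakly basic to epimerise the α-alkoxy centre.

Step 4
Reactants: 7 benzyl chloromethyl ether
Product: 8 (benzyloxymethyl)tributylstannane
Conditions: Bu3SnH, LiN(iPr)2, THF, 0 °C; then 7, −78 °C → rt
Reagents that add atoms: tributyltin hydride CCCC[SnH](CCCC)CCCC
Why: SN2 displacement of the activated α-chloro ether by tributylstannyllithium gives the α-alkoxymethylstannane, a storable source of the hydroxymethyl carbanion.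

Step 5
Reactants: 6 (R)-2-(benzyloxy)-3-(2,5-dimethoxy-4-methylphenyl)-N-methoxy-N-methylpropanamide; 8 (benzyloxymethyl)tributylstannane
Product: 10 (3R)-1,3-bis(benzyloxy)-4-(2,5-dimethoxy-4-methylphenyl)butan-2-one, via benzyloxymethyllithium 9 (not isolated)
Conditions: 8, n-BuLi, THF, −78 °C; then 6, −78 °C; aq NH4Cl
Reagents that add atoms: none
Why: Tin–lithium exchange gives the α-alkoxy organolithium 9, and its addition to the amide stops at the chelated tetrahedral intermediate (Weinreb ketone synthesis), so the ketone is released only on quench and C2' is not exposed to base.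

Step 6
Reactants: 10 (3R)-1,3-bis(benzyloxy)-4-(2,5-dimethoxy-4-methylphenyl)butan-2-one; 11 ethyl vinyl ether
Product: 15 (3S,4R)-4-(benzyloxy)-3-[(benzyloxy)methyl]-5-(2,5-dimethoxy-4-methylphenyl)-3-hydroxypentan-2-one, via 1-ethoxyvinyllithium 12 (not isolated), via 1-ethoxyvinylmagnesium bromide 13 (not isolated), via enol ether adduct 14 (not isolated)
Conditions: 11, t-BuLi, THF, −78 → 0 °C; MgBr2·OEt2, −78 °C; 10 in CH2Cl2, −78 °C; then 1 M HCl, THF, 0 °C
Reagents that add atoms: water O
Why: Chelation-controlled 1,2-addition (Cram chelate model): magnesium ties the carbonyl oxygen to the C2' benzyloxy oxygen in a five-membered ring, the acyl anion equivalent 13 enters from the face bearing the C2' hydrogen, anti to the arylmethyl group, which should set C3' as S, and dilute acid hydrolyses the enol ether 14 to the methyl ketone.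

Step 7
Reactants: 15 (3S,4R)-4-(benzyloxy)-3-[(benzyloxy)methyl]-5-(2,5-dimethoxy-4-methylphenyl)-3-hydroxypentan-2-one
Product: 16 (3S,4R)-5-(2,5-dimethoxy-4-methylphenyl)-3,4-dihydroxy-3-(hydroxymethyl)pentan-2-one
Conditions: H2 (1 atm), Pd/C, EtOAc/EtOH, rt
Reagents that add atoms: none
Why: Hydrogenolysis of both benzyl ethers on palladium; the aryl methyl ethers, the ketone and the C1'–aryl bond are inert at 1 atm.

Step 8
Reactants: 16 (3S,4R)-5-(2,5-dimethoxy-4-methylphenyl)-3,4-dihydroxy-3-(hydroxymethyl)pentan-2-one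
Product: 17 (3S,4R)-4-(tert-butyldimethylsilyloxy)-3-[(tert-butyldimethylsilyloxy)methyl]-5-(2,5-dimethoxy-4-methylphenyl)-3-hydroxypentan-2-one
Conditions: TBSOTf (2.2 equiv), 2,6-lutidine, CH2Cl2, −78 → −20 °C
Reagents that add atoms: tert-butyldimethylsilyl trifluoromethanesulfonate CC(C)(C)[Si](C)(C)OS(=O)(=O)C(F)(F)F
Why: Silylation with a silyl triflate follows steric access (primary, then secondary), so the tertiary C3' hydroxyl should stay free at low temperature with a measured amount of reagent, and 2,6-lutidine is too weak a base to form the enol silane.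

Step 9
Reactants: 18 3-chloro-2-(chloromethyl)prop-1-ene
Product: 19 tributyl[2-(chloromethyl)prop-2-en-1-yl]stannane
Conditions: Bu3SnH, LiN(iPr)2, THF, 0 °C; added to 18 (3 equiv), THF, −78 °C
Reagents that add atoms: tributyltin hydride CCCC[SnH](CCCC)CCCC
Why: Nucleophilic substitution of one allylic chloride by the stannyl anion (direct and allylic displacement give the same product in this symmetrical dichloride), with excess dichloride suppressing the bis-stannane.

Step 10
Reactants: 19 tributyl[2-(chloromethyl)prop-2-en-1-yl]stannane; 20 geranial, (2E)-3,7-dimethylocta-2,6-dienal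
Product: 21 (4S,5E)-2-(chloromethyl)-6,10-dimethylundeca-1,5,9-trien-4-ol
Conditions: (S)-BINOL (20 mol %), Ti(OiPr)4 (10 mol %), 4 Å MS, CH2Cl2, −20 °C; aq NaHCO3
Reagents that add atoms: none
Why: Keck asymmetric allylation: the BINOL–titanium Lewis acid binds the aldehyde and the allylstannane adds 1,2 through an open transition state to one carbonyl face, forming C8'–C9'; the (S) ligand should give the (S) carbinol in the sense known for this catalyst with other aldehydes (to be verified on 21), and the E alkene of geranial is not involved.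

Step 11
Reactants: 21 (4S,5E)-2-(chloromethyl)-6,10-dimethylundeca-1,5,9-trien-4-ol
Product: 22 {[(4S,5E)-2-(chloromethyl)-6,10-dimethylundeca-1,5,9-trien-4-yl]oxy}triethylsilane
Conditions: TESCl, imidazole, CH2Cl2, 0 °C
Reagents that add atoms: chlorotriethylsilane CC[Si](Cl)(CC)CC
Why: Silyl ether formation blocks the carbinol so that its alkoxide cannot displace the allylic halide (five-membered ether) under later basic conditions; TES is chosen because it can later be removed without loss of the TBS ethers.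

Step 12
Reactants: 22 {[(4S,5E)-2-(chloromethyl)-6,10-dimethylundeca-1,5,9-trien-4-yl]oxy}triethylsilane
Product: 23 triethyl{[(4S,5E)-2-(iodomethyl)-6,10-dimethylundeca-1,5,9-trien-4-yl]oxy}silane
Conditions: NaI, acetone, rt, dark
Reagents that add atoms: sodium iodide [Na+].[I-]
Why: Finkelstein halide exchange, driven by precipitation of NaCl from acetone, gives the more reactive allylic iodide.

Step 13
Reactants: 17 (3S,4R)-4-(tert-butyldimethylsilyloxy)-3-[(tert-butyldimethylsilyloxy)methyl]-5-(2,5-dimethoxy-4-methylphenyl)-3-hydroxypentan-2-one; 23 triethyl{[(4S,5E)-2-(iodomethyl)-6,10-dimethylundeca-1,5,9-trien-4-yl]oxy}silane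
Product: 26 (2R,3S,9S,10E)-2-(tert-butyldimethylsilyloxy)-3-[(tert-butyldimethylsilyloxy)methyl]-1-(2,5-dimethoxy-4-methylphenyl)-3,9-dihydroxy-11,15-dimethyl-7-methylidenehexadeca-10,14-dien-4-one, via dilithium alkoxide enolate 24 (not isolated), via triethylsilyl ether 25 (not isolated)
Conditions: LiN(iPr)2 (2.2 equiv), THF, −78 °C; 23, DMPU, −78 → −30 °C; AcOH; crude, PPTS (cat.), MeOH/CH2Cl2, 0 °C
Reagents that add atoms: none
Why: Enolate alkylation: the first equivalent of base forms the C3' alkoxide and the second the enolate at the methyl group, the only enolisable position because C3' is quaternary, which is C-allylated by the allylic iodide (direct and allylic displacement give the same product) to form C5'–C6'; brief PPTS in methanol should remove the secondary allylic TES ether much faster than the TBS ethers.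

Step 14
Reactants: 26 (2R,3S,9S,10E)-2-(tert-butyldimethylsilyloxy)-3-[(tert-butyldimethylsilyloxy)methyl]-1-(2,5-dimethoxy-4-methylphenyl)-3,9-dihydroxy-11,15-dimethyl-7-methylidenehexadeca-10,14-dien-4-one
Product: 28 (2S,3R)-1,3-bis(tert-butyldimethylsilyloxy)-4-(2,5-dimethoxy-4-methylphenyl)-2-[(1R,3S,5R)-3-[(1E)-2,6-dimethylhepta-1,5-dien-1-yl]-5-methyl-2,8-dioxabicyclo[3.2.1]octan-1-yl]butan-2-ol, via chloromercurio ketal 27 (not isolated)
Conditions: HgCl(OAc) (1.3 equiv), Yb(OTf)3 (10 mol %), THF, 0 °C → rt; then NaBH4, 3 M aq NaOH, −20 → 0 °C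
Reagents that add atoms: none
Why: Proposed new method: HgCl(OAc) activates the 1,1-disubstituted C7'=CH2 alkene as a mercurinium ion, the C4' carbonyl oxygen attacks the tertiary carbon C7' (Markovnikov, 5-exo-trig, oxolane ring) to give a cyclic oxocarbenium ion, the C9' hydroxyl adds to C4' (6-endo-trig on the C=O+ bond, 1,3-dioxane ring), and NaBH4 then replaces mercury by hydrogen through a radical chain so that the former methylene becomes the C7' methyl group. The closest known reaction type is the Yb(OTf)3-catalysed, thermodynamically controlled oxymercuration of hemiacetals formed from homoallylic alcohols and an aldehyde or acetone, which gives syn-1,3-dioxanes after borohydride demercuration; here the ketone is tethered and the product is bridged. Each C–O bond formation is reversible under the Lewis acid (ketal opening to the oxocarbenium ion, then deoxymercuration back to ketone and alkene), so the mixture should drain to the most stable organomercurial, in which the C9' dienyl group is equatorial on the chair 1,3-dioxane; this fixes C7' as R relative to the catalyst-set 9'S centre, and the two-carbon C5'–C6' bridge, which must be diaxial, then fixes C4' as R. The step needs attack at C7' of the methylene alkene only: this alkene is the most reactive of the three towards oxymercuration and the only one with an internal oxygen nucleophile at ring-forming distance, and no water or alcohol is present to trap the trisubstituted alkenes. Attack of the tertiary C3' hydroxyl on the same mercurinium ion (6-exo) is a reversible detour that leaves the ketone unused and should revert to the ketal, and the mild mercury salt should spare the dimethoxyarene, the silyl ethers and the allylic C9'–O bond, which protic acid would endanger.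

Step 15
Reactants: 28 (2S,3R)-1,3-bis(tert-butyldimethylsilyloxy)-4-(2,5-dimethoxy-4-methylphenyl)-2-[(1R,3S,5R)-3-[(1E)-2,6-dimethylhepta-1,5-dien-1-yl]-5-methyl-2,8-dioxabicyclo[3.2.1]octan-1-yl]butan-2-ol
Product: 29 (2S,3R)-4-(2,5-dimethoxy-4-methylphenyl)-2-[(1R,3S,5R)-3-[(1E)-2,6-dimethylhepta-1,5-dien-1-yl]-5-methyl-2,8-dioxabicyclo[3.2.1]octan-1-yl]butane-1,2,3-triol
Conditions: Bu4NF, THF, 0 °C → rt
Reagents that add atoms: none
Why: Fluoride-induced cleavage of both silyl ethers (strong Si–F bond), which leaves the ketal, the alkenes and the aryl methyl ethers untouched.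

Step 16
Reactants: 29 (2S,3R)-4-(2,5-dimethoxy-4-methylphenyl)-2-[(1R,3S,5R)-3-[(1E)-2,6-dimethylhepta-1,5-dien-1-yl]-5-methyl-2,8-dioxabicyclo[3.2.1]octan-1-yl]butane-1,2,3-triol
Product: 30 (2S,3R)-4-(2,5-dimethoxy-4-methylphenyl)-2-[(1R,3S,5R)-3-[(1E)-2,6-dimethylhepta-1,5-dien-1-yl]-5-methyl-2,8-dioxabicyclo[3.2.1]octan-1-yl]-2-hydroxybutane-1,3-diyl diacetate
Conditions: Ac2O, pyridine, DMAP (cat.), CH2Cl2, 0 °C → rt
Reagents that add atoms: acetic anhydride CC(=O)OC(C)=O
Why: DMAP-catalysed acylation is fast at the primary and secondary hydroxyls and should fail at the tertiary C3' hydroxyl, which is shielded by the quaternary ketal carbon and two branched neighbours.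

Step 17
Reactants: 30 (2S,3R)-4-(2,5-dimethoxy-4-methylphenyl)-2-[(1R,3S,5R)-3-[(1E)-2,6-dimethylhepta-1,5-dien-1-yl]-5-methyl-2,8-dioxabicyclo[3.2.1]octan-1-yl]-2-hydroxybutane-1,3-diyl diacetate
Product: 31 (2S,3R)-2-[(1R,3S,5R)-3-[(1E)-2,6-dimethylhepta-1,5-dien-1-yl]-5-methyl-2,8-dioxabicyclo[3.2.1]octan-1-yl]-2-hydroxy-4-(4-methyl-3,6-dioxocyclohexa-1,4-dien-1-yl)butane-1,3-diyl diacetate
Conditions: (NH4)2Ce(NO3)6 (2.5 equiv), MeCN/H2O, 0 °C, 15 min
Reagents that add atoms: water O
Why: Oxidative demethylation of a para-dimethoxyarene: two one-electron oxidations of the electron-rich ring with addition of water and loss of methanol give the quinone within minutes at 0 °C, faster than any reaction of the isolated trisubstituted alkenes or acid hydrolysis of the bridged ketal.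

Step 18
Reactants: 31 (2S,3R)-2-[(1R,3S,5R)-3-[(1E)-2,6-dimethylhepta-1,5-dien-1-yl]-5-methyl-2,8-dioxabicyclo[3.2.1]octan-1-yl]-2-hydroxy-4-(4-methyl-3,6-dioxocyclohexa-1,4-dien-1-yl)butane-1,3-diyl diacetate
Product: 32 (2S,3R)-4-(2,5-dihydroxy-4-methylphenyl)-2-[(1R,3S,5R)-3-[(1E)-2,6-dimethylhepta-1,5-dien-1-yl]-5-methyl-2,8-dioxabicyclo[3.2.1]octan-1-yl]-2-hydroxybutane-1,3-diyl diacetate (CNP0160303.2)
Conditions: Na2S2O4, EtOAc/H2O, rt, argon
Reagents that add atoms: none
Why: Two-electron reduction of the quinone by dithionite in a two-phase mixture should give the hydroquinone without touching acetates, ketal or alkenes.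

**Compound list**

1 | 1-bromo-2,5-dimethoxy-4-methylbenzene | COc1cc(Br)c(OC)cc1C | starting material
2 | methyl (R)-oxirane-2-carboxylate | COC(=O)[C@H]1CO1 | starting material
3 | (2,5-dimethoxy-4-methylphenyl)magnesium bromide | COc1cc([Mg]Br)c(OC)cc1C | intermediate
4 | methyl (R)-3-(2,5-dimethoxy-4-methylphenyl)-2-hydroxypropanoate | COC(=O)[C@H](O)Cc1cc(OC)c(C)cc1OC | intermediate
5 | methyl (R)-2-(benzyloxy)-3-(2,5-dimethoxy-4-methylphenyl)propanoate | COC(=O)[C@H](OCc1ccccc1)Cc1cc(OC)c(C)cc1OC | intermediate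
6 | (R)-2-(benzyloxy)-3-(2,5-dimethoxy-4-methylphenyl)-N-methoxy-N-methylpropanamide | CON(C)C(=O)[C@H](OCc1ccccc1)Cc1cc(OC)c(C)cc1OC | intermediate
7 | benzyl chloromethyl ether | ClCOCc1ccccc1 | starting material
8 | (benzyloxymethyl)tributylstannane | CCCC[Sn](CCCC)(CCCC)COCc1ccccc1 | intermediate
9 | benzyloxymethyllithium | [Li]COCc1ccccc1 | intermediate
10 | (3R)-1,3-bis(benzyloxy)-4-(2,5-dimethoxy-4-methylphenyl)butan-2-one | O=C(COCc1ccccc1)[C@@H](Cc1cc(OC)c(C)cc1OC)OCc1ccccc1 | intermediate
11 | ethyl vinyl ether | C=COCC | starting material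
12 | 1-ethoxyvinyllithium | [Li]C(=C)OCC | intermediate
13 | 1-ethoxyvinylmagnesium bromide | Br[Mg]C(=C)OCC | intermediate
14 | (2S,3R)-1,3-bis(benzyloxy)-4-(2,5-dimethoxy-4-methylphenyl)-2-(1-ethoxyethenyl)butan-2-ol | C=C(OCC)[C@](O)(COCc1ccccc1)[C@@H](Cc1cc(OC)c(C)cc1OC)OCc1ccccc1 | intermediate
15 | (3S,4R)-4-(benzyloxy)-3-[(benzyloxy)methyl]-5-(2,5-dimethoxy-4-methylphenyl)-3-hydroxypentan-2-one | CC(=O)[C@](O)(COCc1ccccc1)[C@@H](Cc1cc(OC)c(C)cc1OC)OCc1ccccc1 | intermediate
16 | (3S,4R)-5-(2,5-dimethoxy-4-methylphenyl)-3,4-dihydroxy-3-(hydroxymethyl)pentan-2-one | CC(=O)[C@](O)(CO)[C@@H](Cc1cc(OC)c(C)cc1OC)O | intermediate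
17 | (3S,4R)-4-(tert-butyldimethylsilyloxy)-3-[(tert-butyldimethylsilyloxy)methyl]-5-(2,5-dimethoxy-4-methylphenyl)-3-hydroxypentan-2-one | CC(=O)[C@](O)(CO[Si](C)(C)C(C)(C)C)[C@@H](Cc1cc(OC)c(C)cc1OC)O[Si](C)(C)C(C)(C)C | intermediate
18 | 3-chloro-2-(chloromethyl)prop-1-ene | C=C(CCl)CCl | starting material
19 | tributyl[2-(chloromethyl)prop-2-en-1-yl]stannane | C=C(CCl)C[Sn](CCCC)(CCCC)CCCC | intermediate
20 | geranial, (2E)-3,7-dimethylocta-2,6-dienal | O=C/C=C(\C)CCC=C(C)C | starting material
21 | (4S,5E)-2-(chloromethyl)-6,10-dimethylundeca-1,5,9-trien-4-ol | C=C(CCl)C[C@@H](/C=C(\C)CCC=C(C)C)O | intermediate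
22 | {[(4S,5E)-2-(chloromethyl)-6,10-dimethylundeca-1,5,9-trien-4-yl]oxy}triethylsilane | C=C(CCl)C[C@@H](/C=C(\C)CCC=C(C)C)O[Si](CC)(CC)CC | intermediate
23 | triethyl{[(4S,5E)-2-(iodomethyl)-6,10-dimethylundeca-1,5,9-trien-4-yl]oxy}silane | C=C(CI)C[C@@H](/C=C(\C)CCC=C(C)C)O[Si](CC)(CC)CC | intermediate
24 | dilithium alkoxide enolate of 17 (C3'–OLi; C4'(OLi)=CH2) | [Li]OC(=C)[C@](O[Li])(CO[Si](C)(C)C(C)(C)C)[C@@H](Cc1cc(OC)c(C)cc1OC)O[Si](C)(C)C(C)(C)C | intermediate
25 | (2R,3S,9S,10E)-2-(tert-butyldimethylsilyloxy)-3-[(tert-butyldimethylsilyloxy)methyl]-1-(2,5-dimethoxy-4-methylphenyl)-3-hydroxy-11,15-dimethyl-7-methylidene-9-(triethylsilyloxy)hexadeca-10,14-dien-4-one | CC(C)(C)[Si](C)(C)OC[C@](O)([C@@H](Cc1cc(OC)c(C)cc1OC)O[Si](C)(C)C(C)(C)C)C(=O)CCC(=C)C[C@@H](/C=C(\C)CCC=C(C)C)O[Si](CC)(CC)CC | intermediate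
26 | (2R,3S,9S,10E)-2-(tert-butyldimethylsilyloxy)-3-[(tert-butyldimethylsilyloxy)methyl]-1-(2,5-dimethoxy-4-methylphenyl)-3,9-dihydroxy-11,15-dimethyl-7-methylidenehexadeca-10,14-dien-4-one | CC(C)(C)[Si](C)(C)OC[C@](O)([C@@H](Cc1cc(OC)c(C)cc1OC)O[Si](C)(C)C(C)(C)C)C(=O)CCC(=C)C[C@@H](/C=C(\C)CCC=C(C)C)O | intermediate
27 | chloromercurio ketal: 28 with CH2HgCl in place of the 5-methyl group of the bicycle, (1R,3S,5R) | CC(C)(C)[Si](C)(C)OC[C@](O)([C@@H](Cc1cc(OC)c(C)cc1OC)O[Si](C)(C)C(C)(C)C)[C@]12CC[C@](C[Hg]Cl)(C[C@@H](/C=C(\C)CCC=C(C)C)O1)O2 | intermediate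
28 | (2S,3R)-1,3-bis(tert-butyldimethylsilyloxy)-4-(2,5-dimethoxy-4-methylphenyl)-2-[(1R,3S,5R)-3-[(1E)-2,6-dimethylhepta-1,5-dien-1-yl]-5-methyl-2,8-dioxabicyclo[3.2.1]octan-1-yl]butan-2-ol | CC(C)(C)[Si](C)(C)OC[C@](O)([C@@H](Cc1cc(OC)c(C)cc1OC)O[Si](C)(C)C(C)(C)C)[C@]12CC[C@](C)(C[C@@H](/C=C(\C)CCC=C(C)C)O1)O2 | intermediate
29 | (2S,3R)-4-(2,5-dimethoxy-4-methylphenyl)-2-[(1R,3S,5R)-3-[(1E)-2,6-dimethylhepta-1,5-dien-1-yl]-5-methyl-2,8-dioxabicyclo[3.2.1]octan-1-yl]butane-1,2,3-triol | OC[C@](O)([C@@H](Cc1cc(OC)c(C)cc1OC)O)[C@]12CC[C@](C)(C[C@@H](/C=C(\C)CCC=C(C)C)O1)O2 | intermediate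
30 | (2S,3R)-4-(2,5-dimethoxy-4-methylphenyl)-2-[(1R,3S,5R)-3-[(1E)-2,6-dimethylhepta-1,5-dien-1-yl]-5-methyl-2,8-dioxabicyclo[3.2.1]octan-1-yl]-2-hydroxybutane-1,3-diyl diacetate | CC(=O)OC[C@](O)([C@@H](Cc1cc(OC)c(C)cc1OC)OC(C)=O)[C@]12CC[C@](C)(C[C@@H](/C=C(\C)CCC=C(C)C)O1)O2 | intermediate
31 | (2S,3R)-2-[(1R,3S,5R)-3-[(1E)-2,6-dimethylhepta-1,5-dien-1-yl]-5-methyl-2,8-dioxabicyclo[3.2.1]octan-1-yl]-2-hydroxy-4-(4-methyl-3,6-dioxocyclohexa-1,4-dien-1-yl)butane-1,3-diyl diacetate | CC(=O)OC[C@](O)([C@@H](CC1=CC(=O)C(C)=CC1=O)OC(C)=O)[C@]12CC[C@](C)(C[C@@H](/C=C(\C)CCC=C(C)C)O1)O2 | intermediate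
32 | (2S,3R)-4-(2,5-dihydroxy-4-methylphenyl)-2-[(1R,3S,5R)-3-[(1E)-2,6-dimethylhepta-1,5-dien-1-yl]-5-methyl-2,8-dioxabicyclo[3.2.1]octan-1-yl]-2-hydroxybutane-1,3-diyl diacetate (CNP0160303.2) | CC(=O)OC[C@](O)([C@@H](Cc1cc(O)c(C)cc1O)OC(C)=O)[C@]12CC[C@](C)(C[C@@H](/C=C(\C)CCC=C(C)C)O1)O2 | target

**Totals**

Total step count: 18.
Longest linear sequence: 13 steps (steps 1, 2, 3, 5, 6, 7, 8, 13, 14, 15, 16, 17, 18, from 1 and 2 to 32).

**Steps most likely to fail**

1. Step 14 (Proposed new method). What may go wrong: the oxymercuration does not reach equilibrium, so that the C7' epimer with the axial dienyl group, or the pyranone from attack of the C3' hydroxyl, survives to the reduction; or the organomercurial reverts to the alkene during demercuration. Fallback with known reactions only, in which C7' is set by reagent control before the fragments are joined and the rings close by ordinary ketalisation; it sets out from 22 and 17 and comes back at 28. Acetate displacement on 22 (KOAc, DMF, 50 °C) gives the allylic acetate F1, and K2CO3 in MeOH at 0 °C gives the allylic alcohol F2. Sharpless asymmetric epoxidation of F2 (Ti(OiPr)4, L-(+)-diethyl tartrate, t-BuOOH, 4 Å MS, CH2Cl2, −20 °C; the tartrate that gives (2S,3S) epoxides from E allylic alcohols such as (E)-hex-2-en-1-ol) should give the epoxy alcohol F3, only the alkene of the allylic alcohol reacting. LiAlH4 (THF, 0 °C) opens the epoxide at its CH2 to the 1,2-diol F4, whose new methyl group is the C7' methyl. Tosylation of the primary hydroxyl (TsCl, Et3N, cat. Bu2SnO, CH2Cl2) gives the monotosylate F5, and K2CO3 in MeOH closes the terminal epoxide F6. The dilithium species 24 (from 17 as in step 13) opens F6 at CH2 in the presence of LiClO4 (THF, −78 °C → rt) to give the γ-hydroxy ketone F7 with the C5'–C6' bond in place. PPTS in MeOH/CH2Cl2 then removes the TES group, and the 7',9'-dihydroxy ketone should close to 28 by acid-catalysed intramolecular ketalisation, the thermodynamic sink of such keto diols.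

2. Step 13. What may go wrong: proton transfer from the product to unreacted enolate with double allylation, O-allylation of the C3' alkoxide, or loss of the sensitive allylic iodide by elimination before it is alkylated. Fallback: the C5'–C6' bond is made by π-allyl chemistry of zerovalent palladium (Tsuji–Trost allylation of a preformed ketone enolate) instead of a direct displacement; it sets out from 17 and the allylic chloride 22 (the iodide 23 is not needed) and comes back at 26. The dilithium species 24 is generated as before, LiCl and Pd(PPh3)4 (5 mol %) are added, then 22 in THF at 0 °C → rt. Oxidative addition gives a 2-substituted π-allyl palladium complex whose two termini are equivalent, so only one constitution can form, and the soft electrophile favours C- over O-attack and mono-allylation. The product is the TES ether 25, which is treated with PPTS in MeOH as in step 13 to give 26.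

3. Step 6. What may go wrong: poor facial selectivity, because magnesium can also chelate the carbonyl with the primary benzyloxymethyl oxygen and leave the C2' centre to react through an open arrangement, together with enolisation of the ketone by the basic reagent. Fallback: C3' is set under polar Felkin–Anh control with the two carbon nucleophiles introduced in the reverse order, which leads to the same C3' configuration; it sets out from 4 and comes back at 17. 4 is silylated (TBSCl, imidazole, DMF) to the silyl ether F8 and converted into the Weinreb amide F9 (MeNHOMe·HCl, i-PrMgCl, THF, −20 °C). 1-Ethoxyvinyllithium 12 gives the 2-ethoxy enone F10. Benzyloxymethyllithium 9 (THF, −78 °C, no chelating metal) should add anti to the non-chelating silyloxy group to give the carbinol F11, whose enol ether is hydrolysed with 1 M HCl to the methyl ketone F12. Hydrogenolysis (H2, Pd/C, EtOAc) gives the primary alcohol F13, and TBSCl with imidazole silylates only this primary hydroxyl to give 17, which also avoids the selective bis-silylation of step 8.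

**Further compounds**

F1 | step 14 | (4S,5E)-6,10-dimethyl-2-methylidene-4-(triethylsilyloxy)undeca-5,9-dien-1-yl acetate | C=C(COC(C)=O)C[C@@H](/C=C(\C)CCC=C(C)C)O[Si](CC)(CC)CC
F2 | step 14 | (4S,5E)-6,10-dimethyl-2-methylidene-4-(triethylsilyloxy)undeca-5,9-dien-1-ol | C=C(CO)C[C@@H](/C=C(\C)CCC=C(C)C)O[Si](CC)(CC)CC
F3 | step 14 | {(2S)-2-[(2S,3E)-4,8-dimethyl-2-(triethylsilyloxy)nona-3,7-dien-1-yl]oxiran-2-yl}methanol | OC[C@@]1(C[C@@H](/C=C(\C)CCC=C(C)C)O[Si](CC)(CC)CC)CO1
F4 | step 14 | (2S,4S,5E)-2,6,10-trimethyl-4-(triethylsilyloxy)undeca-5,9-diene-1,2-diol | OC[C@@](C)(O)C[C@@H](/C=C(\C)CCC=C(C)C)O[Si](CC)(CC)CC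
F5 | step 14 | (2S,4S,5E)-2-hydroxy-2,6,10-trimethyl-4-(triethylsilyloxy)undeca-5,9-dien-1-yl 4-methylbenzenesulfonate | Cc1ccc(cc1)S(=O)(=O)OC[C@@](C)(O)C[C@@H](/C=C(\C)CCC=C(C)C)O[Si](CC)(CC)CC
F6 | step 14 | (2S)-2-methyl-2-[(2S,3E)-4,8-dimethyl-2-(triethylsilyloxy)nona-3,7-dien-1-yl]oxirane | C[C@]1(C[C@@H](/C=C(\C)CCC=C(C)C)O[Si](CC)(CC)CC)CO1
F7 | step 14 | (2R,3S,7R,9S,10E)-2-(tert-butyldimethylsilyloxy)-3-[(tert-butyldimethylsilyloxy)methyl]-1-(2,5-dimethoxy-4-methylphenyl)-3,7-dihydroxy-7,11,15-trimethyl-9-(triethylsilyloxy)hexadeca-10,14-dien-4-one | CC(C)(C)[Si](C)(C)OC[C@](O)([C@@H](Cc1cc(OC)c(C)cc1OC)O[Si](C)(C)C(C)(C)C)C(=O)CC[C@@](C)(O)C[C@@H](/C=C(\C)CCC=C(C)C)O[Si](CC)(CC)CC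
F0 | step 13 | none | none
F8 | step 6 | methyl (R)-2-(tert-butyldimethylsilyloxy)-3-(2,5-dimethoxy-4-methylphenyl)propanoate | COC(=O)[C@H](O[Si](C)(C)C(C)(C)C)Cc1cc(OC)c(C)cc1OC
F9 | step 6 | (R)-2-(tert-butyldimethylsilyloxy)-3-(2,5-dimethoxy-4-methylphenyl)-N-methoxy-N-methylpropanamide | CON(C)C(=O)[C@H](O[Si](C)(C)C(C)(C)C)Cc1cc(OC)c(C)cc1OC
F10 | step 6 | (4R)-4-(tert-butyldimethylsilyloxy)-5-(2,5-dimethoxy-4-methylphenyl)-2-ethoxypent-1-en-3-one | C=C(OCC)C(=O)[C@H](O[Si](C)(C)C(C)(C)C)Cc1cc(OC)c(C)cc1OC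
F11 | step 6 | (3S,4R)-3-[(benzyloxy)methyl]-4-(tert-butyldimethylsilyloxy)-5-(2,5-dimethoxy-4-methylphenyl)-2-ethoxypent-1-en-3-ol | C=C(OCC)[C@](O)(COCc1ccccc1)[C@@H](Cc1cc(OC)c(C)cc1OC)O[Si](C)(C)C(C)(C)C
F12 | step 6 | (3S,4R)-3-[(benzyloxy)methyl]-4-(tert-butyldimethylsilyloxy)-5-(2,5-dimethoxy-4-methylphenyl)-3-hydroxypentan-2-one | CC(=O)[C@](O)(COCc1ccccc1)[C@@H](Cc1cc(OC)c(C)cc1OC)O[Si](C)(C)C(C)(C)C
F13 | step 6 | (3S,4R)-4-(tert-butyldimethylsilyloxy)-5-(2,5-dimethoxy-4-methylphenyl)-3-hydroxy-3-(hydroxymethyl)pentan-2-one | CC(=O)[C@](O)(CO)[C@@H](Cc1cc(OC)c(C)cc1OC)O[Si](C)(C)C(C)(C)C
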